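Each J charged stands as J, as L or as something unseen, so the green run at 12.0 h, with 8.2% of J and 36.6% of L, holds 55.2% unseen.

| flask | J | Q | remark | time |
|---|---|---|---|---|
| green | 2.8 M | 200 mM (held) | the very flask that is asked about, followed so far |  |
| flask | 2.8 M | 200 mM (held) |  | 30 h |

- green (time / h: L / %, J / %): 1.50: 13.2, 64.3; 4.00: 22.3, 35.8; 8.00: 33.7, 16.1; 12.0: 36.6, 8.2

(readings scatter by 1 percentage point)

- the numbers in the tables scatter by 1 percentage point (one standard deviation)
- at the start none of Q is in solution

- the L standing at 30 h, as a percentage of the J charged
- the change that raises the amount of L at 30 h, in percent of the J charged most ("none" if none brings more than 2 percentage points) (noon / dusk / none)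
- amount of L at 30 h, in percent of the J charged, after dusk

- noon: doubling the transfer coefficient of Q, all else as stated
- dusk: doubling the saturation concentration of Q, all else as stated

I fold the hours into one count. In the green run J falls from 16.1% to 8.2% between 8.00 h and 12.0 h, which reads as a late pseudo-first-order constant of 0.169 h⁻¹ and a half-life of 4.11 h, both carrying the scatter of two readings. The half-life count, the asked time divided by this half-life, is 7.30. It says how many halvings the flask gets, and that many leave about 0.634% of the J charged. So y is close to the share of lost J that became L, and the ratio to watch on a repeat is L per J lost, not the clock. At 12.0 h that share reads 39.9%, which is my y.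

One number is not enough, since the count holds nothing of Q: it says how far J falls, not where J goes. The green run already shows 13.2% of L at 1.50 h, about a third of its 12.0 h reading, so I see no lag for noon to shorten. That leaves dusk as my first choice, and I give it no size, since the green run holds Q at the one setting of 200 mM.

The forecast gives 40% for y, none as the best change and 40% after dusk, holding that “Neither change has a clear lever on selectivity”. On the best change I part from it.

The flask gives 42.2%, and dusk is the best change: it lifts L by 17 percentage points to 59.0%, while noon brings 0.16 points.

    Q ⇌ G, rate k1*(csat - [G]) (kL = 72.0 h⁻¹)
    J + G → L (k = 0.500 M⁻¹ h⁻¹)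
    J → X (k = 0.0620 h⁻¹)
    2 J → E (k = 0.0290 M⁻¹ h⁻¹)

In this flask G stands at 99.1% of saturation by 3.00 h, and the slowness of the crossing barely moves L. The count's 0.634% of J stands above the 0.391% in the flask at 30.0 h.

For the neighbour with 1.1 M of J and the same hours, I carry the same count of 7.30, which leaves about 0.634% of its J. The computed neighbour keeps 0.56% of its J and holds 51.5% of L.

The readings are calculated on assumed constants, noise included.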